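The constant I could read for the east flask was a ratio, not a rate. Its target stood at 25.1% after 5.00 min and 25.1% after 80.0 min, which looked like thermodynamic control.

| setting | east | south-east | flask |
|---|---|---|---|
| starting material | 0.0010 M | 0.0010 M | 0.0010 M |
| protic impurity | 0.020 mM | 0.020 mM | 0.0200 mM |
| temperature | 40 °C | 46 °C | 40 °C |
| remark | the very flask that is asked about, followed so far | run made earlier |  |
| time |  |  | 1.5 h |

- east (time / min: target / %, starting material / %): 5.00: 25.1, 22.1; 15.0: 25.1, 22.5; 25.0: 25.0, 22.2; 40.0: 24.8, 21.6; 60.0: 25.3, 21.8; 80.0: 25.1, 21.6
- south-east (time / min: target / %, starting material / %): 5.00: 20.6, 23.4; 15.0: 20.5, 23.4; 25.0: 20.6, 23.3; 40.0: 20.3, 22.8; 60.0: 20.3, 23.1; 80.0: 20.2, 23.3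

(each reading ± 0.3 percentage points)

- epsilon: at 1.5 h raise the temperature by 10 K, then wait 25 min
- zeta: change nothing and wait 25 min more
- alpha: at 1.5 h add starting material, 50.0% of the amount charged, then wait 25 min
- theta: at 1.5 h take out 90% of the target then present, then wait 25 min

- target that was removed still counts
- the analysis behind the earlier runs scatters by 0.3 percentage points, standard deviation
- additions bring no volume worth counting

1. target, in percent of the starting material first charged, at 1.5 h
2. the option that brings most further target ("none" if no option brings more than 2 percentage points) (epsilon / zeta / alpha / theta / none)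
3. target present, with what was taken out counted in, in percent of the starting material first charged, after zeta
4. target present, with what was taken out counted in, in percent of the starting material first charged, after theta

The two readings of the east flask summed to 46.7% of the charge after 80.0 min, so I assumed that the unseen rest was a reversible reservoir, which the runs could not prove. Taking one starting material each, the protic impurity could claim 2.00%, which left a pool of 98.0%. The mean target reading was 25.1%, so the plateau share, the part of the pool that stands as target, read 25.6%.

I then turned the settings one after the other. Time came first: the flat readings led me to expect 25.1% at 1.5 h and the same figure after zeta. Temperature came next: the south-east run ended at 20.2%, lower than the east run, so I expected epsilon to lose target. Removal came third: theta takes out 22.6%, and I took it that the rest of the pool would return to the plateau share, so I reckoned a gain of 17 percentage points and a total of 41.9%. Addition came last: alpha should yield the plateau share of what is added, which is less than the gain I reckoned for theta. I therefore chose theta, whose reckoned gain exceeds the margin.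

The forecast gave 25% now, 25% after zeta and 41.9% after theta, which it chose, reading the plateau as “a rapid equilibrium rather than slow kinetics”.

The flask gave 24.8% at 1.5 h, 24.8% after zeta and 41.5% after theta, a gain of 17 points; epsilon lost 6.7 points.

    target ⇌ isomer of the product (k = 0.0273 s⁻¹, Ea = 88.0 kJ mol⁻¹)
    starting material ⇌ target (K = 1.13, k = 0.0335 s⁻¹, Ea = 92.0 kJ mol⁻¹, ΔH = −33.0 kJ mol⁻¹)
    starting material ⇌ isomer of the product (K = 2.33, k = 0.00153 s⁻¹, Ea = 101 kJ mol⁻¹, ΔH = 1.00 kJ mol⁻¹)
    starting material + protic impurity → quenched substrate (k = 82.5 L mol⁻¹ s⁻¹, Ea = 49.0 kJ mol⁻¹)
    (constants at 40 °C)

The unseen part of the flask held 51.2% of isomer of the product after 90.0 min, beside 2.00% of quenched substrate, with the protic impurity down to 0%. Applied to the 50.0% added in alpha, the plateau share of 25.6% gave 13 points, and that option brought 13 points.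

The earlier runs and the new flask are simulated with made-up constants.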